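**Strategy.** Ring A (C1–C6; C1 carbinol, C3 CMe2, C4 CHBr) is not built as a cyclohexane. Its C1(OH)–C7 unit is the retron of a benzilic ester ring contraction of a cycloheptane-1,2-dione, and because C1 and C4 lie 1,4 across ring A the C4 oxygen can be the internal alkoxide. Transannular hemiketal formation and 1,2-shift expel C7 as a lactone carbonyl, giving a 2-oxabicyclo[2.2.2]octanone in which C4 dictates C1; either dione carbonyl leads to the same lactone. Bromide then enters C4 with inversion, C7 acylates a bromocyclohexylmethyllithium made by enantiospecific bromonium cyclisation, and the C7 ketone closes the cyclopentane by aldol.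

Key step: step 7

Remark: ring A atoms are C1–C6 and the linker carbon is C7; hydrindane atoms carry primed indane locants (C1′ bears C7, C2′ the secondary OH, C3a′ the angular methyl, C4′ Br, C7′ the tertiary OH, C7a′ the ring-fusion H). 1,3-Dibromo-3-methylbutan-2-one is assumed to be made rather than bought.

**Ring A fragment**

Step 1
Reactants: 1 3-methylbutan-2-one
Product: 2 1,3-dibromo-3-methylbutan-2-one
Conditions: Br2 (2.05 equiv), PBr3 (cat.), CH2Cl2, −10 → 20 °C
Reagents that add atoms: bromine, BrBr
Why: Acid-catalysed α-bromination through the enols puts the first bromine on the tertiary carbon and the second on the methyl carbon, because the tertiary position cannot take a second halogen.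

Step 2
Reactants: 2 1,3-dibromo-3-methylbutan-2-one; 3 buta-1,3-diene
Product: 4 2,2-dimethylcyclohept-4-en-1-one
Conditions: Fe2(CO)9 (1.2 equiv), 3 (excess), benzene, 60 °C, sealed tube
Reagents that add atoms: none
Why: Iron-mediated oxyallyl (4+3) cycloaddition: Fe2(CO)9 reduces 2 to an iron-bound 2-oxyallyl cation that adds across s-cis buta-1,3-diene, so the seven-membered ring forms with the gem-dimethyl carbon next to the carbonyl and the alkene opposite to it.

Step 3
Reactants: 4 2,2-dimethylcyclohept-4-en-1-one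
Product: 5 (1R)-2,2-dimethylcyclohept-4-en-1-ol
Conditions: (S)-1-methyl-3,3-diphenyltetrahydro-1H,3H-pyrrolo[1,2-c][1,3,2]oxazaborole (10 mol %), BH3·SMe2 (0.7 equiv), THF, −20 °C; MeOH
Reagents that add atoms: none
Why: Corey–Bakshi–Shibata reduction in which the fully substituted CMe2 flank is the large group, so the (S)-catalyst should deliver hydride to the face that gives the (R)-carbinol, the future C4 of ring A.

Step 4
Reactants: 5 (1R)-2,2-dimethylcyclohept-4-en-1-ol
Product: 6 tert-butyl{[(1R)-2,2-dimethylcyclohept-4-en-1-yl]oxy}dimethylsilane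
Conditions: TBSOTf, 2,6-lutidine, CH2Cl2, 0 °C
Reagents that add atoms: tert-butyldimethylsilyl trifluoromethanesulfonate, CC(C)(C)[Si](C)(C)OS(=O)(=O)C(F)(F)F
Why: Silylation of the hindered neopentyl-type alcohol with the silyl triflate masks the C4 oxygen so that it survives oxidation of the alkene to the dione and can later be unmasked as the internal nucleophile.

Step 5
Reactants: 6 tert-butyl{[(1R)-2,2-dimethylcyclohept-4-en-1-yl]oxy}dimethylsilane
Product: 7 (5R)-5-[(tert-butyldimethylsilyl)oxy]-4,4-dimethylcycloheptane-1,2-diol (cis-diol; both facial diastereomers)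
Conditions: OsO4 (2 mol %), N-methylmorpholine N-oxide, acetone/H2O, 25 °C
Reagents that add atoms: N-methylmorpholine N-oxide, C[N+]1([O-])CCOCC1; water, O
Why: Upjohn dihydroxylation (syn addition by catalytic OsO4) of the only alkene, in which both facial diastereomers are usable because the two new carbinol centres become carbonyl carbons in the next step.

Step 6
Reactants: 7 (5R)-5-[(tert-butyldimethylsilyl)oxy]-4,4-dimethylcycloheptane-1,2-diol
Product: 8 (5R)-5-[(tert-butyldimethylsilyl)oxy]-4,4-dimethylcycloheptane-1,2-dione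
Conditions: DMSO, (CF3CO)2O, CH2Cl2, −60 °C; Et3N, −60 → 0 °C
Reagents that add atoms: none
Why: Swern-type oxidation with trifluoroacetic anhydride-activated DMSO oxidises both secondary alcohols of the vicinal diol to the 1,2-dione without cleaving the C–C bond, and the silyl ether is untouched.

Step 7
Reactants: 8 (5R)-5-[(tert-butyldimethylsilyl)oxy]-4,4-dimethylcycloheptane-1,2-dione
Product: 11 (1R,4R)-4-hydroxy-6,6-dimethyl-2-oxabicyclo[2.2.2]octan-3-one, via hydroxy dione 9 (not isolated), via transannular hemiketal 10 (not isolated)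
Conditions: HF·pyridine, MeCN, 0 °C; concentrate; then KOt-Bu (1.1 equiv), THF, 0 → 25 °C; aq. NH4Cl
Reagents that add atoms: none
Why: Desilylation frees the C4 hydroxyl (9), which adds across the ring to either dione carbonyl to give the 8-oxabicyclo[3.2.1]octane hemiketal 10 (5-exo-trig closure of the oxolane ring), and its alkoxide then undergoes the 1,2-shift of the ring CH2 from the hemiketal carbon to the neighbouring ketone carbon while the hemiketal carbon collapses to the lactone carbonyl C7; this is a benzilic ester rearrangement with an internal alkoxide, the closest known type being the alkoxide- or hydroxide-mediated benzilic ring contraction of cyclic 1,2-diones. The six-membered carbocycle is closed by that 1,2-alkyl shift (a bicyclo[3.2.1] to bicyclo[2.2.2] skeletal shift), not by cyclisation of a chain. The only new stereocentre, C1, is controlled by the one-atom oxygen bridge: C7 and the C4 oxygen must be cis, so the (R) configuration set at C4 in step 3 is relayed to (R)-C1. The step needs chemoselectivity for the internal alkoxide over external nucleophiles and over enolisation of the dione, which the five-membered hemiketal and the non-nucleophilic base should secure; regioselectivity is not needed, because attack at either carbonyl followed by shift of the adjacent CH2 gives the same lactone 11. The driving force is the exchange of a seven-membered 1,2-dione for an ester and a six-membered ring.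

Step 8
Reactants: 11 (1R,4R)-4-hydroxy-6,6-dimethyl-2-oxabicyclo[2.2.2]octan-3-one
Product: 12 (1R,4R)-1,4-dihydroxy-N-methoxy-N,3,3-trimethylcyclohexane-1-carboxamide
Conditions: MeNH(OMe)·HCl, AlMe3, CH2Cl2, 0 → 25 °C; Rochelle salt work-up
Reagents that add atoms: N,O-dimethylhydroxylamine hydrochloride, CNOC.Cl
Why: Weinreb aminolysis of the strained bridged lactone by the aluminium amide frees the C4 hydroxyl (axial, cis to the carboxamide) without touching a stereocentre and turns C7 into an acyl donor for a single organometallic addition.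

Step 9
Reactants: 12 (1R,4R)-1,4-dihydroxy-N-methoxy-N,3,3-trimethylcyclohexane-1-carboxamide
Product: 13 (1R,4S)-4-bromo-1-hydroxy-N-methoxy-N,3,3-trimethylcyclohexane-1-carboxamide
Conditions: PPh3, CBr4, CH2Cl2, 0 → 25 °C
Reagents that add atoms: carbon tetrabromide, BrC(Br)(Br)Br
Why: Appel reaction: bromide displaces the alkoxyphosphonium group at the secondary C4 by SN2 with inversion, which puts bromine equatorial and cis to the tertiary C1 hydroxyl as in the target, while the tertiary alcohol and the amide do not react.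

**Bromocyclohexane fragment**

Step 10
Reactants: 14 pent-1-en-4-yne
Product: 16 (2E)-3-methylhexa-2,5-dien-1-ol, via alkenylalane 15 (not isolated)
Conditions: AlMe3 (2 equiv), Cp2ZrCl2 (20 mol %), CH2Cl2, 0 → 25 °C; then n-BuLi, THF, −78 °C; (CH2O)n, −78 → 25 °C
Reagents that add atoms: trimethylaluminium, C[Al](C)C; paraformaldehyde (as formaldehyde), C=O
Why: Negishi zirconium-catalysed carboalumination adds methyl and aluminium syn across the terminal alkyne to give the (E)-alkenylalane 15 regioselectively, and its ate complex is trapped by formaldehyde with retention of the alkene geometry, the isolated terminal alkene reacting far more slowly.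

Step 11
Reactants: 16 (2E)-3-methylhexa-2,5-dien-1-ol
Product: 17 [(2R,3R)-3-methyl-3-(prop-2-en-1-yl)oxiran-2-yl]methanol
Conditions: Ti(OiPr)4 (10 mol %), D-(−)-diethyl tartrate (12 mol %), t-BuOOH, 4 Å molecular sieves, CH2Cl2, −20 °C
Reagents that add atoms: tert-butyl hydroperoxide, CC(C)(C)OO
Why: Sharpless asymmetric epoxidation of the (E)-allylic alcohol, in which D-(−)-diethyl tartrate should deliver oxygen to the face that gives the (2R,3R)-epoxide (the mirror-image outcome of the L-tartrate epoxidation of geraniol), which fixes the absolute configuration of the later C3a′ and C4′ and leaves the allyl alkene alone.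

Step 12
Reactants: 17 [(2R,3R)-3-methyl-3-(prop-2-en-1-yl)oxiran-2-yl]methanol
Product: 18 (2S,3R)-2-(iodomethyl)-3-methyl-3-(prop-2-en-1-yl)oxirane
Conditions: PPh3, I2, imidazole, CH2Cl2, 0 °C
Reagents that add atoms: iodine, II
Why: Appel-type iodination converts the primary alcohol into the primary iodide by SN2 at the CH2 group without opening the trisubstituted epoxide.

Step 13
Reactants: 18 (2S,3R)-2-(iodomethyl)-3-methyl-3-(prop-2-en-1-yl)oxirane; 19 methyl 3-oxobutanoate
Product: 21 methyl 5-[(2R,3R)-3-methyl-3-(prop-2-en-1-yl)oxiran-2-yl]-3-oxopentanoate, via acetoacetate dianion 20 (not isolated)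
Conditions: 19, NaH, THF, 0 °C; n-BuLi, 0 °C; then 18, −20 → 0 °C; aq. NH4Cl
Reagents that add atoms: none
Why: Alkylation of the acetoacetate dianion 20 takes place at its more basic terminal carbon by SN2 at the primary iodide, leaving the 1,3-dicarbonyl unit as the later cyclisation terminator.

Step 14
Reactants: 21 methyl 5-[(2R,3R)-3-methyl-3-(prop-2-en-1-yl)oxiran-2-yl]-3-oxopentanoate
Product: 22 methyl (6S,7R)-6-bromo-7-hydroxy-7-methyl-3-oxodec-9-enoate
Conditions: Li2NiBr4 (THF solution), 0 → 25 °C; aqueous work-up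
Reagents that add atoms: dilithium tetrabromonickelate, [Li+].[Li+].Br[Ni-2](Br)(Br)Br
Why: Li2NiBr4 opens the trisubstituted epoxide by SN2 attack of bromide at the less substituted carbon with inversion, giving the anti bromohydrin with bromine on the secondary carbon (C6 S) and the tertiary alcohol (C7 R) in place.

Step 15
Reactants: 22 methyl (6S,7R)-6-bromo-7-hydroxy-7-methyl-3-oxodec-9-enoate
Product: 23 methyl (1S,2S,3S)-3-bromo-2-methyl-6-oxo-2-(prop-2-en-1-yl)cyclohexane-1-carboxylate
Conditions: TfOH (0.2 equiv), (CF3)2CHOH, 0 °C, 0.01 M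
Reagents that add atoms: none
Why: Acid ionisation of the tertiary alcohol with backside participation of the anti bromine gives a configurationally defined bromonium ion that is opened at the tertiary carbon by the β-keto ester enol through a chair transition state (enantiospecific bromonium-induced cation–olefin cyclisation, 6-endo closure), which puts Br equatorial, the methyl group axial and the allyl group equatorial on the new quaternary carbon, while the ester carbon settles equatorial by enolisation.

Step 16
Reactants: 23 methyl (1S,2S,3S)-3-bromo-2-methyl-6-oxo-2-(prop-2-en-1-yl)cyclohexane-1-carboxylate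
Product: 24 (2R,3S,4S)-4-bromo-2-(hydroxymethyl)-3-methyl-3-(prop-2-en-1-yl)cyclohexan-1-ol (both C1 epimers)
Conditions: LiAlH4, THF, −20 → 0 °C
Reagents that add atoms: none
Why: LiAlH4 reduces the ester to the CH2OH group and the ketone to a carbinol whose configuration is irrelevant, while the neopentyl secondary bromide resists hydride displacement.

Step 17
Reactants: 24 (2R,3S,4S)-4-bromo-2-(hydroxymethyl)-3-methyl-3-(prop-2-en-1-yl)cyclohexan-1-ol
Product: 25 (2R,3S,4S)-4-bromo-2-{[(tert-butyldimethylsilyl)oxy]methyl}-3-methyl-3-(prop-2-en-1-yl)cyclohexan-1-ol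
Conditions: TBSCl, imidazole, CH2Cl2, 0 °C
Reagents that add atoms: tert-butyldimethylsilyl chloride, CC(C)(C)[Si](C)(C)Cl
Why: The primary alcohol is silylated much faster than the hindered secondary one, which leaves only the ring carbinol free for oxidation.

Step 18
Reactants: 25 (2R,3S,4S)-4-bromo-2-{[(tert-butyldimethylsilyl)oxy]methyl}-3-methyl-3-(prop-2-en-1-yl)cyclohexan-1-ol
Product: 26 (2R,3S,4S)-4-bromo-2-{[(tert-butyldimethylsilyl)oxy]methyl}-3-methyl-3-(prop-2-en-1-yl)cyclohexan-1-one
Conditions: Dess–Martin periodinane, NaHCO3, CH2Cl2, 25 °C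
Reagents that add atoms: none
Why: Dess–Martin oxidation returns the ring ketone under non-basic conditions, and the α-carbon keeps its CH2OSi group equatorial, which is also the thermodynamic arrangement.

Step 19
Reactants: 26 (2R,3S,4S)-4-bromo-2-{[(tert-butyldimethylsilyl)oxy]methyl}-3-methyl-3-(prop-2-en-1-yl)cyclohexan-1-one
Product: 27 (1R,2R,3S,4S)-4-bromo-2-{[(tert-butyldimethylsilyl)oxy]methyl}-1,3-dimethyl-3-(prop-2-en-1-yl)cyclohexan-1-ol
Conditions: MeLi, CeCl3, THF, −78 °C
Reagents that add atoms: methyllithium, [Li]C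
Why: The non-basic organocerium reagent adds 1,2 without enolisation or β-elimination, and the axial methyl group on the 1,3-related quaternary carbon blocks axial attack, so the new methyl group enters equatorially and the tertiary hydroxyl ends axial (C7′ R).

Step 20
Reactants: 27 (1R,2R,3S,4S)-4-bromo-2-{[(tert-butyldimethylsilyl)oxy]methyl}-1,3-dimethyl-3-(prop-2-en-1-yl)cyclohexan-1-ol
Product: 28 (1R,2R,3S,4S)-4-bromo-2-(hydroxymethyl)-1,3-dimethyl-3-(prop-2-en-1-yl)cyclohexan-1-ol
Conditions: TBAF, THF, 0 → 25 °C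
Reagents that add atoms: none
Why: Fluoride cleaves the primary silyl ether and leaves the tertiary alcohol and the secondary bromide untouched.

Step 21
Reactants: 28 (1R,2R,3S,4S)-4-bromo-2-(hydroxymethyl)-1,3-dimethyl-3-(prop-2-en-1-yl)cyclohexan-1-ol
Product: 29 (1R,2S,3S,4S)-4-bromo-2-(iodomethyl)-1,3-dimethyl-3-(prop-2-en-1-yl)cyclohexan-1-ol
Conditions: PPh3, I2, imidazole, CH2Cl2, 0 °C
Reagents that add atoms: iodine, II
Why: Appel-type iodination is selective for the primary hydroxyl, the tertiary alcohol being inert under these conditions.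

**Union and endgame**

Step 22
Reactants: 29 (1R,2S,3S,4S)-4-bromo-2-(iodomethyl)-1,3-dimethyl-3-(prop-2-en-1-yl)cyclohexan-1-ol; 13 (1R,4S)-4-bromo-1-hydroxy-N-methoxy-N,3,3-trimethylcyclohexane-1-carboxamide
Product: 31 1-[(1R,4S)-4-bromo-1-hydroxy-3,3-dimethylcyclohexyl]-2-[(1S,2S,3S,6R)-3-bromo-6-hydroxy-2,6-dimethyl-2-(prop-2-en-1-yl)cyclohexyl]ethan-1-one, via alkyllithium 30 (not isolated)
Conditions: 29, MeLi (1.0 equiv), Et2O/pentane, −78 °C; t-BuLi (2.1 equiv), −78 °C; then 13 pre-treated with LiN(SiMe3)2 (1.0 equiv) in THF, −78 °C; aq. NH4Cl at −78 °C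
Reagents that add atoms: none
Why: Lithium–iodine exchange at the primary iodide with two equivalents of t-BuLi is far faster at −78 °C than exchange at the hindered secondary bromide or 5-exo carbolithiation of the allyl group, and the alkyllithium 30 adds once to the Weinreb amide through a stable chelated tetrahedral intermediate (Weinreb ketone synthesis), so C7 arrives as a ketone that is enolisable only towards C1′.

Step 23
Reactants: 31 the ketone from step 22
Product: 32 2-[(1S,2S,3R,6S)-6-bromo-2-{2-[(1R,4S)-4-bromo-1-hydroxy-3,3-dimethylcyclohexyl]-2-oxoethyl}-3-hydroxy-1,3-dimethylcyclohexyl]acetaldehyde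
Conditions: O3, CH2Cl2/MeOH, −78 °C; Me2S
Reagents that add atoms: ozone, [O-][O+]=O
Why: Ozonolysis with reductive work-up cleaves the only alkene to the aldehyde whose carbonyl carbon becomes C2′.

Step 24
Reactants: 32 the keto aldehyde from step 23
Product: 33 [(1R,4S)-4-bromo-1-hydroxy-3,3-dimethylcyclohexyl][(1S,2R,3aS,4S,7R,7aS)-4-bromo-2,7-dihydroxy-3a,7-dimethyloctahydro-1H-inden-1-yl]methanone
Conditions: LiN(SiMe3)2 (3.2 equiv), THF, −78 °C; AcOH at −78 °C
Reagents that add atoms: none
Why: Intramolecular aldol reaction: the ketone can enolise only at C1′, and its lithium (Z)-enolate closes the five-membered ring on the aldehyde (5-exo-trig with the enolate exocyclic) through a lithium-bridged closed transition state that makes the acyl group and the new hydroxyl cis, both on the face opposite to the angular methyl group (C1′ S, C2′ R), while joining the two equatorial arms gives the trans-hydrindane.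

Step 25
Reactants: 33 the β-hydroxy ketone from step 24
Product: 34 (1R,4S)-4-bromo-1-{(R)-[(1S,2R,3aS,4S,7R,7aS)-4-bromo-2,7-dihydroxy-3a,7-dimethyloctahydro-1H-inden-1-yl](hydroxy)methyl}-3,3-dimethylcyclohexan-1-ol (CNP0144982.1)
Conditions: Et2BOMe, THF/MeOH (4:1), −78 °C; NaBH4, −78 → −40 °C; AcOH, then MeOH co-evaporation
Reagents that add atoms: none
Why: Narasaka–Prasad reduction: Et2BOMe ties the secondary C2′ hydroxyl and the ketone oxygen into a six-membered boron chelate (the hindered tertiary hydroxyls exchange more slowly) and external hydride attacks it to give the 1,3-syn diol, that is (R)-C7.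

**Compound list**

1 | 3-methylbutan-2-one | CC(=O)C(C)C | starting material
2 | 1,3-dibromo-3-methylbutan-2-one | BrCC(=O)C(C)(C)Br | intermediate
3 | buta-1,3-diene | C=CC=C | starting material
4 | 2,2-dimethylcyclohept-4-en-1-one | CC1(C)CC=CCCC1=O | intermediate
5 | (1R)-2,2-dimethylcyclohept-4-en-1-ol | CC1(C)CC=CCC[C@H]1O | intermediate
6 | tert-butyl{[(1R)-2,2-dimethylcyclohept-4-en-1-yl]oxy}dimethylsilane | CC1(C)CC=CCC[C@H]1O[Si](C)(C)C(C)(C)C | intermediate
7 | (5R)-5-[(tert-butyldimethylsilyl)oxy]-4,4-dimethylcycloheptane-1,2-diol (cis-diol, both facial diastereomers, diol centres left open) | CC1(C)CC(O)C(O)CC[C@H]1O[Si](C)(C)C(C)(C)C | intermediate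
8 | (5R)-5-[(tert-butyldimethylsilyl)oxy]-4,4-dimethylcycloheptane-1,2-dione | CC1(C)CC(=O)C(=O)CC[C@H]1O[Si](C)(C)C(C)(C)C | intermediate
9 | (5R)-5-hydroxy-4,4-dimethylcycloheptane-1,2-dione | CC1(C)CC(=O)C(=O)CC[C@H]1O | intermediate (not isolated)
10 | (1R,5R)-1-hydroxy-6,6-dimethyl-8-oxabicyclo[3.2.1]octan-2-one (transannular hemiketal; the regioisomer from attack at the other carbonyl forms too and converges on 11) | CC1(C)C[C@@]2(O)O[C@@H]1CCC2=O | intermediate (not isolated)
11 | (1R,4R)-4-hydroxy-6,6-dimethyl-2-oxabicyclo[2.2.2]octan-3-one | CC1(C)C[C@]2(O)CC[C@H]1OC2=O | intermediate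
12 | (1R,4R)-1,4-dihydroxy-N-methoxy-N,3,3-trimethylcyclohexane-1-carboxamide | CC1(C)C[C@@](O)(C(=O)N(C)OC)CC[C@H]1O | intermediate
13 | (1R,4S)-4-bromo-1-hydroxy-N-methoxy-N,3,3-trimethylcyclohexane-1-carboxamide | CC1(C)C[C@@](O)(C(=O)N(C)OC)CC[C@@H]1Br | intermediate
14 | pent-1-en-4-yne | C=CCC#C | starting material
15 | dimethyl[(1E)-2-methylpenta-1,4-dien-1-yl]alane | C[Al](C)/C=C(\C)CC=C | intermediate (not isolated)
16 | (2E)-3-methylhexa-2,5-dien-1-ol | OC/C=C(\C)CC=C | intermediate
17 | [(2R,3R)-3-methyl-3-(prop-2-en-1-yl)oxiran-2-yl]methanol | OC[C@H]1O[C@]1(C)CC=C | intermediate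
18 | (2S,3R)-2-(iodomethyl)-3-methyl-3-(prop-2-en-1-yl)oxirane | IC[C@H]1O[C@]1(C)CC=C | intermediate
19 | methyl 3-oxobutanoate | COC(=O)CC(C)=O | starting material
20 | lithium sodium dianion of methyl 3-oxobutanoate | [Li+].[Na+].COC(=O)[CH-]C(=O)[CH2-] | intermediate (not isolated)
21 | methyl 5-[(2R,3R)-3-methyl-3-(prop-2-en-1-yl)oxiran-2-yl]-3-oxopentanoate | COC(=O)CC(=O)CC[C@H]1O[C@]1(C)CC=C | intermediate
22 | methyl (6S,7R)-6-bromo-7-hydroxy-7-methyl-3-oxodec-9-enoate | COC(=O)CC(=O)CC[C@H](Br)[C@](C)(O)CC=C | intermediate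
23 | methyl (1S,2S,3S)-3-bromo-2-methyl-6-oxo-2-(prop-2-en-1-yl)cyclohexane-1-carboxylate | COC(=O)[C@@H]1C(=O)CC[C@H](Br)[C@@]1(C)CC=C | intermediate
24 | (2R,3S,4S)-4-bromo-2-(hydroxymethyl)-3-methyl-3-(prop-2-en-1-yl)cyclohexan-1-ol (both C1 epimers) | OC[C@@H]1C(O)CC[C@H](Br)[C@@]1(C)CC=C | intermediate
25 | (2R,3S,4S)-4-bromo-2-{[(tert-butyldimethylsilyl)oxy]methyl}-3-methyl-3-(prop-2-en-1-yl)cyclohexan-1-ol | CC(C)(C)[Si](C)(C)OC[C@@H]1C(O)CC[C@H](Br)[C@@]1(C)CC=C | intermediate
26 | (2R,3S,4S)-4-bromo-2-{[(tert-butyldimethylsilyl)oxy]methyl}-3-methyl-3-(prop-2-en-1-yl)cyclohexan-1-one | CC(C)(C)[Si](C)(C)OC[C@@H]1C(=O)CC[C@H](Br)[C@@]1(C)CC=C | intermediate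
27 | (1R,2R,3S,4S)-4-bromo-2-{[(tert-butyldimethylsilyl)oxy]methyl}-1,3-dimethyl-3-(prop-2-en-1-yl)cyclohexan-1-ol | CC(C)(C)[Si](C)(C)OC[C@@H]1[C@](C)(O)CC[C@H](Br)[C@@]1(C)CC=C | intermediate
28 | (1R,2R,3S,4S)-4-bromo-2-(hydroxymethyl)-1,3-dimethyl-3-(prop-2-en-1-yl)cyclohexan-1-ol | OC[C@@H]1[C@](C)(O)CC[C@H](Br)[C@@]1(C)CC=C | intermediate
29 | (1R,2S,3S,4S)-4-bromo-2-(iodomethyl)-1,3-dimethyl-3-(prop-2-en-1-yl)cyclohexan-1-ol | IC[C@@H]1[C@](C)(O)CC[C@H](Br)[C@@]1(C)CC=C | intermediate
30 | lithium alkoxide of {[(1S,2S,3S,6R)-3-bromo-6-hydroxy-2,6-dimethyl-2-(prop-2-en-1-yl)cyclohexyl]methyl}lithium | [Li]C[C@@H]1[C@](C)(O[Li])CC[C@H](Br)[C@@]1(C)CC=C | intermediate (not isolated)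
31 | 1-[(1R,4S)-4-bromo-1-hydroxy-3,3-dimethylcyclohexyl]-2-[(1S,2S,3S,6R)-3-bromo-6-hydroxy-2,6-dimethyl-2-(prop-2-en-1-yl)cyclohexyl]ethan-1-one | CC1(C)C[C@@](O)(C(=O)C[C@@H]2[C@](C)(O)CC[C@H](Br)[C@@]2(C)CC=C)CC[C@@H]1Br | intermediate
32 | 2-[(1S,2S,3R,6S)-6-bromo-2-{2-[(1R,4S)-4-bromo-1-hydroxy-3,3-dimethylcyclohexyl]-2-oxoethyl}-3-hydroxy-1,3-dimethylcyclohexyl]acetaldehyde | CC1(C)C[C@@](O)(C(=O)C[C@@H]2[C@](C)(O)CC[C@H](Br)[C@@]2(C)CC=O)CC[C@@H]1Br | intermediate
33 | [(1R,4S)-4-bromo-1-hydroxy-3,3-dimethylcyclohexyl][(1S,2R,3aS,4S,7R,7aS)-4-bromo-2,7-dihydroxy-3a,7-dimethyloctahydro-1H-inden-1-yl]methanone | CC1(C)C[C@@](O)(C(=O)[C@@H]2[C@H](O)C[C@]3(C)[C@@H](Br)CC[C@@](C)(O)[C@@H]23)CC[C@@H]1Br | intermediate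
34 | (1R,4S)-4-bromo-1-{(R)-[(1S,2R,3aS,4S,7R,7aS)-4-bromo-2,7-dihydroxy-3a,7-dimethyloctahydro-1H-inden-1-yl](hydroxy)methyl}-3,3-dimethylcyclohexan-1-ol | CC1(C)C[C@@](O)([C@H](O)[C@@H]2[C@H](O)C[C@]3(C)[C@@H](Br)CC[C@@](C)(O)[C@@H]23)CC[C@@H]1Br | target

**Step count.** Total: 25 steps. Longest linear sequence: 16 steps (steps 10–21, then 22–25, from 14 to 34); the ring A branch is 13 steps (steps 1–9, then 22–25).

**Steps most likely to fail**

1. Step 9 (bromide at C4). Displacement at an axial neopentyl carbinol is slow, so E2 loss towards C5, a 1,2-methyl shift from C3, or transannular ether formation by the tertiary C1 hydroxyl may overtake substitution. The fallback sets out from 5 and comes back at 13: bromine is introduced on the conformationally mobile seven-membered ring before the contraction, and the contraction is then run with external hydroxide. Appel reaction of 5 (PPh3, CBr4) should give, with inversion, (5S)-5-bromo-4,4-dimethylcyclohept-1-ene F1. OsO4/N-methylmorpholine N-oxide gives (5S)-5-bromo-4,4-dimethylcycloheptane-1,2-diol F2, and trifluoroacetic anhydride-activated DMSO gives (5S)-5-bromo-4,4-dimethylcycloheptane-1,2-dione F3. Aqueous KOH then brings about the classical benzilic acid ring contraction to (1R,4S)-4-bromo-1-hydroxy-3,3-dimethylcyclohexane-1-carboxylic acid F4, which forms together with its C1 epimer and is separated by crystallisation. Amide coupling of F4 with MeNH(OMe)·HCl (EDC, HOBt) returns to 13. The price is that C1 is no longer relayed from C4.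

2. Step 15 (bromonium cyclisation). The tertiary cation may lose a proton to an allylic bromide, the enol may be alkylated on oxygen, or the bromonium ion may be passed between alkenes with erosion of enantiopurity under the acidic conditions. The fallback sets out from 22 and comes back at 23: SOCl2 in Et2O at 0 °C converts the tertiary alcohol, with retention through the bromonium ion, into the tertiary chloride methyl (6S,7R)-6-bromo-7-chloro-7-methyl-3-oxodec-9-enoate F5. Solvolysis of F5 in (CF3)2CHOH buffered with K2CO3 at 25 °C ionises the chloride without strong acid and gives 23 by the same chair cyclisation.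

3. Step 22 (fragment union). Bromine–lithium exchange may compete with iodine–lithium exchange, the alkyllithium may cyclise onto the allyl group on warming, or a second addition to the new ketone may occur. The fallback sets out from 11 and 29 and comes back at 31, replacing the organolithium by an organozinc reagent and the amide by a thioester. Me2AlSEt (from AlMe3 and EtSH) opens lactone 11 to S-ethyl (1R,4R)-1,4-dihydroxy-3,3-dimethylcyclohexane-1-carbothioate F6, and Appel bromination gives S-ethyl (1R,4S)-4-bromo-1-hydroxy-3,3-dimethylcyclohexane-1-carbothioate F7. Zinc dust with LiCl in THF at 25 °C inserts only into the primary C–I bond of 29 to give {[(1S,2S,3S,6R)-3-bromo-6-hydroxy-2,6-dimethyl-2-(prop-2-en-1-yl)cyclohexyl]methyl}zinc iodide F8, used in solution. PdCl2(PPh3)2-catalysed Fukuyama coupling of F8 with F7 gives 31.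

**Further compounds**

F1 | step 9 | (5S)-5-bromo-4,4-dimethylcyclohept-1-ene | CC1(C)CC=CCC[C@@H]1Br
F2 | step 9 | (5S)-5-bromo-4,4-dimethylcycloheptane-1,2-diol (cis-diol, both facial diastereomers) | CC1(C)CC(O)C(O)CC[C@@H]1Br
F3 | step 9 | (5S)-5-bromo-4,4-dimethylcycloheptane-1,2-dione | CC1(C)CC(=O)C(=O)CC[C@@H]1Br
F4 | step 9 | (1R,4S)-4-bromo-1-hydroxy-3,3-dimethylcyclohexane-1-carboxylic acid | CC1(C)C[C@@](O)(C(O)=O)CC[C@@H]1Br
F5 | step 15 | methyl (6S,7R)-6-bromo-7-chloro-7-methyl-3-oxodec-9-enoate | COC(=O)CC(=O)CC[C@H](Br)[C@](C)(Cl)CC=C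
F6 | step 22 | S-ethyl (1R,4R)-1,4-dihydroxy-3,3-dimethylcyclohexane-1-carbothioate | CC1(C)C[C@@](O)(C(=O)SCC)CC[C@H]1O
F7 | step 22 | S-ethyl (1R,4S)-4-bromo-1-hydroxy-3,3-dimethylcyclohexane-1-carbothioate | CC1(C)C[C@@](O)(C(=O)SCC)CC[C@@H]1Br
F8 | step 22 | {[(1S,2S,3S,6R)-3-bromo-6-hydroxy-2,6-dimethyl-2-(prop-2-en-1-yl)cyclohexyl]methyl}zinc iodide | I[Zn]C[C@@H]1[C@](C)(O)CC[C@H](Br)[C@@]1(C)CC=C
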